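**Retrosynthetic overview**
1. Feature: in ring A, C6 (with its OMe) and C7 (with its OH) form a methoxyacetyl two-carbon unit. It lies between C8, a bare CH on C8a, and C5, a carbon at the carboxyl level on C4a. Ring A is therefore the bis-enol of a 1,3-dione fused to the C4a–C8a edge of ring C.
2. Key disconnection: C7–C8 (lateral Claisen) and C5–C6 (Dieckmann) are cut together. This leaves methyl methoxyacetate and a 4-pyranone (ring C, already carrying ring B) with CH3 on the future C8a and CO2Me on the future C4a.
3. Ring C: O1–C2 and C2–C3 are cut to a formamide acetal carbon and an acyclic tricarbonyl compound. The tricarbonyl comes from methyl acetoacetate and 3,4,5-trimethoxyphenylacetyl chloride (C4–C4a bond).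
4. Order of rings: ring B is bought, ring C is closed in step 3, and ring A is closed last in step 4. No protecting group and no stereocentre is involved.

Key step: step 4

Remark on the chemistry: the target is achiral. Compounds 4, 6 and 10 are drawn as keto tautomers, and their single methine centre enolises fast, so it carries no descriptor. The push-pull alkene of 6 is drawn E, but its geometry is labile and has no consequence.

**Step 1**
Reactants: 1 3,4,5-trimethoxyphenylacetic acid
Product: 2 3,4,5-trimethoxyphenylacetyl chloride
Conditions: (COCl)2 (1.2 equiv), cat. DMF, CH2Cl2, 0 °C → rt; evaporate and use crude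
Reagents that add atoms: oxalyl chloride, O=C(Cl)C(=O)Cl
Why: Acid chloride formation through the catalytic Vilsmeier-type chloroiminium species is mild and gives only gaseous by-products, and the aryl methyl ethers and the benzylic methylene are inert to it.

**Step 2**
Reactants: 2 3,4,5-trimethoxyphenylacetyl chloride; 3 methyl acetoacetate
Product: 4 methyl 2-acetyl-3-oxo-4-(3,4,5-trimethoxyphenyl)butanoate (enolised tricarbonyl compound)
Conditions: MgCl2 (1.0 equiv), pyridine (2.0 equiv), CH2Cl2, 0 °C → rt; cold 1 M HCl wash
Reagents that add atoms: none
Why: Soft enolisation of the β-keto ester as its magnesium chelate (MgCl2/pyridine C-acylation of an active methylene compound) sends the acyl chloride to carbon and not to oxygen, the product stays bound as a chelate that resists further acylation, and pyridine is too weak a base to convert the arylacetyl chloride into its ketene to a harmful degree.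

**Step 3**
Reactants: 4 methyl 2-acetyl-3-oxo-4-(3,4,5-trimethoxyphenyl)butanoate; 5 N,N-dimethylformamide dimethyl acetal
Product: 7 methyl 2-methyl-4-oxo-5-(3,4,5-trimethoxyphenyl)-4H-pyran-3-carboxylate, via enaminone 6 (not isolated)
Conditions: 5 (1.1 equiv), toluene, 50 °C; then AcOH, 80 °C
Reagents that add atoms: none
Why: This is a formamide acetal condensation followed by addition-elimination ring closure, the 4-pyranone counterpart of the deoxybenzoin-to-isoflavone synthesis: the central methine has only one hydrogen and cannot form an enaminone, the benzylic methylene is more acidic than the acetyl methyl group (arylacetones condense at this carbon), and in acetic acid the enol oxygen of the acetyl group adds to the enamine carbon and expels dimethylamine.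

**Step 4**
Reactants: 7 methyl 2-methyl-4-oxo-5-(3,4,5-trimethoxyphenyl)-4H-pyran-3-carboxylate; 8 methyl methoxyacetate
Product: 11 5,7-dihydroxy-6-methoxy-3-(3,4,5-trimethoxyphenyl)-4H-chromen-4-one, via lateral Claisen ketone 9 (not isolated), via ring A diketone 10 (not isolated)
Conditions: LiN(iPr)2 (1.05 equiv), THF, −78 °C; 8 (1.2 equiv), −78 → −20 °C; LiN(iPr)2 (2.6 equiv), −78 → 0 °C; 1 M HCl
Reagents that add atoms: none
Why: Proposed new method: the first charge of LiN(iPr)2 removes a proton from the 2-methyl group of 7, which is vinylogous to both the C4 ketone and the C3 ester, and the lateral dienolate attacks the inductively activated, lithium-chelating ester 8 in a crossed Claisen condensation that forms C7–C8 and leaves 9 as its stabilised C8 enolate. The second charge of base takes up the methanol set free and deprotonates the only α-position left, the methoxy-bearing C6, and this more reactive terminus of the dianion attacks the neighbouring ester carbon in a Dieckmann condensation that forms C5–C6 and closes ring A in a 6-(enolendo)-exo-trig mode to give 10. Double enolisation of 10 to the aromatic bis-phenoxide makes the sequence irreversible and erases the labile C6 methine, so no stereocentre has to be controlled, and acid then releases 11 with free hydroxyls at C5 and C7 and the methoxy group at C6, where the acetate unit delivered it. The closest known reaction types are the Staunton–Weinreb annulation of ortho-toluate anions, the lateral Claisen condensation of 2-methyl-4-pyranones and 2-methylchromones with esters, and the base-induced closure of 2-(2-oxoalkyl)benzoates to naphthalene-1,3-diols; running both bond formations in one flask on a 4-pyranone-3-carboxylate to grow ring A of an isoflavone is what is new. Site selectivity in the first bond is secured because only acylation at the lateral carbon keeps the pyranone conjugation and is drained as an enolate (acylation at C3 is undone by methoxide), and because no free amide base is present when 8 enters and the anion of 7 is too weak a base to enolise it. In the second bond the ester is chosen over the C4 ketone because C4 lies in planar ring C and bonding to it would demand a bridged bicyclo[3.3.1] skeleton with a bridgehead alkene, and carbon wins over the enolate oxygen because the dianion reacts at its least stabilised carbon while any enol lactone is reopened by methoxide.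

**Compound list**
1 | 3,4,5-trimethoxyphenylacetic acid | OC(=O)Cc1cc(OC)c(OC)c(OC)c1 | starting material
2 | 3,4,5-trimethoxyphenylacetyl chloride | ClC(=O)Cc1cc(OC)c(OC)c(OC)c1 | intermediate
3 | methyl acetoacetate | COC(=O)CC(C)=O | starting material
4 | methyl 2-acetyl-3-oxo-4-(3,4,5-trimethoxyphenyl)butanoate | COC(=O)C(C(C)=O)C(=O)Cc1cc(OC)c(OC)c(OC)c1 | intermediate
5 | N,N-dimethylformamide dimethyl acetal | COC(OC)N(C)C | starting material
6 | methyl (4E)-2-acetyl-5-(dimethylamino)-3-oxo-4-(3,4,5-trimethoxyphenyl)pent-4-enoate | COC(=O)C(C(C)=O)C(=O)/C(=C/N(C)C)c1cc(OC)c(OC)c(OC)c1 | intermediate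
7 | methyl 2-methyl-4-oxo-5-(3,4,5-trimethoxyphenyl)-4H-pyran-3-carboxylate | COC(=O)c1c(C)occ(-c2cc(OC)c(OC)c(OC)c2)c1=O | intermediate
8 | methyl methoxyacetate | COCC(=O)OC | starting material
9 | methyl 2-(3-methoxy-2-oxopropyl)-4-oxo-5-(3,4,5-trimethoxyphenyl)-4H-pyran-3-carboxylate | COCC(=O)Cc1occ(-c2cc(OC)c(OC)c(OC)c2)c(=O)c1C(=O)OC | intermediate
10 | 6-methoxy-3-(3,4,5-trimethoxyphenyl)-6,8-dihydro-4H-chromene-4,5,7-trione | COC1C(=O)Cc2occ(-c3cc(OC)c(OC)c(OC)c3)c(=O)c2C1=O | intermediate
11 | 5,7-dihydroxy-6-methoxy-3-(3,4,5-trimethoxyphenyl)-4H-chromen-4-one | COc1cc(-c2coc3cc(O)c(OC)c(O)c3c2=O)cc(OC)c1OC | target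

Total step count: 4
Longest linear sequence: 4 steps (1 → 2 → 4 → 7 → 11)

**Steps most likely to fail**

**1. Step 4 (the proposed new method).**
What may go wrong:
- Proton transfer from the freshly formed ketone to unreacted lateral anion stalls the Claisen stage.
- The methoxyacetate is enolised and condenses with itself.
- The ring closes through the enolate oxygen instead of through C6.
- Methoxide or amide adds in a conjugate sense to the unsubstituted pyranone carbon and opens ring C.

The fallback uses known chemistry, with ring A bought and ring C closed last. It sets out from 1 and comes back at 11. Acid 1 is condensed with 2-methoxybenzene-1,3,5-triol (iretol, COc1c(O)cc(O)cc1O) in BF3·OEt2 at about 80 °C. This is a Friedel–Crafts acylation, and the two free ring positions are equivalent. It gives 1-(2,4,6-trihydroxy-3-methoxyphenyl)-2-(3,4,5-trimethoxyphenyl)ethan-1-one F1. Vilsmeier-type one-carbon insertion on F1 with DMF, BF3·OEt2 and MeSO2Cl at 50–70 °C then closes ring C through the less hindered ortho-hydroxyl to 11. Closure through the other ortho-hydroxyl would give 5,7-dihydroxy-8-methoxy-3-(3,4,5-trimethoxyphenyl)-4H-chromen-4-one F2. F2 is to be converted into 11 by base-induced ring opening and reclosure (K2CO3, aqueous ethanol, heat; Wessely–Moser-type isomerisation).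

**2. Step 3.**
What may go wrong:
- Site selectivity between the two ketone flanks is poor, so that condensation occurs at the acetyl methyl group instead of the benzylic methylene.
- A second condensation takes place at the activated 2-methyl group of the product.
- Methanol or dimethylamine removes the acetyl group by retro-Claisen cleavage.

The fallback sets out from 3 and comes back at 7. It removes the site question by symmetry and attaches ring B afterwards. Compound 3 is C-acetylated (acetyl chloride, MgCl2, pyridine, CH2Cl2) to methyl 2-acetyl-3-oxobutanoate F3. Condensation of F3 with 5 in toluene gives methyl (E)-2-acetyl-5-(dimethylamino)-3-oxopent-4-enoate F4. Treatment of F4 with I2 in CHCl3 at rt iodinates the enaminone α-carbon and triggers addition-elimination closure, in the way 3-iodochromones are made from 2-hydroxyaryl enaminones. This gives methyl 5-iodo-2-methyl-4-oxo-4H-pyran-3-carboxylate F5. Suzuki–Miyaura coupling of F5 with (3,4,5-trimethoxyphenyl)boronic acid (COc1cc(B(O)O)cc(OC)c1OC) under Pd(PPh3)4, Na2CO3, DME/H2O, 80 °C delivers 7.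

**3. Step 2.**
What may go wrong:
- The arylacetyl chloride forms its ketene, which then dimerises.
- The enolate is acylated on oxygen.
- The acetyl group is lost from the tricarbonyl compound during work-up.

The fallback sets out from 1 and comes back at 4. It reverses the order of the two acylations and avoids the arylacetyl chloride. Acid 1 is activated with 1,1'-carbonyldiimidazole in THF to 1-(1H-imidazol-1-yl)-2-(3,4,5-trimethoxyphenyl)ethan-1-one F6. In the same flask F6 reacts with potassium methyl malonate (KO2CCH2CO2Me), MgCl2 and Et3N in a decarboxylative Claisen condensation of a magnesium malonate half-ester. This gives methyl 3-oxo-4-(3,4,5-trimethoxyphenyl)butanoate F7. C-acetylation of F7 with acetyl chloride, MgCl2 and pyridine in CH2Cl2 gives 4.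

**Further compounds**
F1 | step 4 | 1-(2,4,6-trihydroxy-3-methoxyphenyl)-2-(3,4,5-trimethoxyphenyl)ethan-1-one | COc1c(O)cc(O)c(C(=O)Cc2cc(OC)c(OC)c(OC)c2)c1O
F2 | step 4 | 5,7-dihydroxy-8-methoxy-3-(3,4,5-trimethoxyphenyl)-4H-chromen-4-one | COc1cc(-c2coc3c(OC)c(O)cc(O)c3c2=O)cc(OC)c1OC
F3 | step 3 | methyl 2-acetyl-3-oxobutanoate | COC(=O)C(C(C)=O)C(C)=O
F4 | step 3 | methyl (E)-2-acetyl-5-(dimethylamino)-3-oxopent-4-enoate | COC(=O)C(C(C)=O)C(=O)/C=C/N(C)C
F5 | step 3 | methyl 5-iodo-2-methyl-4-oxo-4H-pyran-3-carboxylate | COC(=O)c1c(C)occ(I)c1=O
F6 | step 2 | 1-(1H-imidazol-1-yl)-2-(3,4,5-trimethoxyphenyl)ethan-1-one | O=C(Cc1cc(OC)c(OC)c(OC)c1)n1ccnc1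
F7 | step 2 | methyl 3-oxo-4-(3,4,5-trimethoxyphenyl)butanoate | COC(=O)CC(=O)Cc1cc(OC)c(OC)c(OC)c1
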